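You sent me 4 questions and a hunch that X in solution was the thing to watch, so I reckoned on that.

    Z ⇌ L + X (K1 = 0.48 M, k1 = 0.0902 s⁻¹)
    Q ⇌ X, rate k2*(cs2 - [X]) while solid is left; crystals form when [X] > cs2 (cs2 = 45 mM, k2 = 0.346 s⁻¹)
    Z + X ⇌ Z.X, settled at all times (K3 = 1.01 L mol⁻¹)

Z 1.2 M; time 40 s

* L at 40 s, in percent of the Z charged
* concentration of X in solution at 4.0 s, in percent of saturation
* the change that raises the amount of L at 40 s, in percent of the Z charged most ("none" if none brings more than 2 percentage points) (ochre / red / none)
* amount of L at 40 s, in percent of the Z charged, after red

- ochre: doubling the dissolution coefficient of step 2, all else as stated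
- red: doubling the solubility in step 2, all else as stated

- what is said of X includes Q and Z.X
- Q is a solid; its amount is given per volume of the solution
- run time (flask): 40 s

I froze [X] at one level for the whole run and left Z.X out. Once crystals stand, [X] sits above the solubility by an overhang, and Q grows at the dissolution coefficient times that overhang. So the mean overhang is the Q made, divided by that coefficient and the time. For the Q made I took the L allowed at [X] equal to the solubility, 91.4 % of the Z charged, which put [X] at 0.124 M. With [X] frozen, the first step is pseudo-first-order, and its balance puts L at the equilibrium constant over itself plus [X], 79.4 % of the Z charged; I called this share of the Z charged, reckoned at a frozen level, the balance share. The approach takes 8.81 s, shorter than the 40 s run, so I committed to the balance share as the answer: 79.4 %.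

On this reckoning ochre lowers the level to 0.0846 M, which lifts the balance share by 5.6 percentage points. Red, reckoned the same way, raises the level to 0.163 M and gives 74.6 %. My choice was ochre. A level frozen over the run says nothing about 4.0 s, so I gave no figure for sat.

The forecast put L at 82 %, above my figure, X in solution at 330 % of saturation, and L after red at 78 %; it chose ochre, on the ground that “Faster crystallisation removes X sooner”.

The flask gave L 82.6 %, X in solution at 330 % of saturation at 4.0 s, ochre as the best change with 3.6 points, and L 76.4 % after red. Its [X] at 40.0 s was 0.0657 M, lower than my frozen level, and its L stood 3.2 points over my balance share. Carried to 400 s, the same rule gives a balance share of 90.1 %, and L in the flask stood at 91.1 %.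

For the neighbour flask with 2.0 M of Z, held to the same time, the rule gives a balance share of 73.0 %. The computed L there was 78.2 %.

(The constants used here are invented; the result is computed.)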